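**Plan**

- Retrosynthesis: the chain C3–C4 bond (sp3–sp2) is cut by a B-alkyl Suzuki–Miyaura coupling, with the chain ketone carried as a silyl-protected carbinol. The allyl group on pyranone C2 is cut by a decarboxylative allylic alkylation.
- The pyranone is then cut at C2–C3 and at C4=C5 in one operation, back to an acyclic lactate ether aldehyde and a two-carbon phosphonoacetate. The west half is cut at ArCH2–CH= and at the carbinol–alkyne bond.
- Enabling feature: in the 2H-pyran-3(6H)-one, C2 lies between ring oxygen O1 and the C3 ketone, C6 is fully substituted and C4=C5 is cis within the ring. An allyl carboxylate on C2 therefore makes C2 the only carbon acid for ring closure and later leaves as CO2.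
- Forward order: ether formation, oxidation, tandem Z-olefination/Dieckmann closure of the only ring (step 4), stereoconvergent allylation (step 5), hydroboration/Suzuki union with the west vinyl iodide (step 13), three end-game steps.
- Stereochemistry: the single stereocentre (S at pyranone C2) is formed racemic in step 4, erased in the palladium enolate and reset by the chiral PHOX ligand in step 5. The two E chain alkenes come from syn-carboalumination and syn-hydrozirconation and are retained in both cross-couplings.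

Key step: step 4

Remark on the chemistry: the sense of induction of (S)-t-BuPHOX on the oxygen-bearing enolate is assumed to match that of carbocyclic α-methyl allyl β-keto esters; if it proved opposite, the (R)-ligand would be used.

Ar = 2-methoxy-3-methyl-5-[tri(propan-2-yl)silyloxy]phenyl.

**Route**

Step 1
Reactants: 1 lactic acid (racemic); 2 prop-2-en-1-ol
Product: 3 prop-2-en-1-yl 2-hydroxypropanoate (allyl lactate, racemic)
Conditions: 2 (3 equiv), H2SO4 (cat.), toluene, reflux, Dean–Stark
Reagents that add atoms: none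
Why: Fischer esterification driven by azeotropic removal of water; the lactate stereocentre is left racemic because it is erased in step 5.

Step 2
Reactants: 3 allyl lactate; 4 2,2-dimethyloxirane
Product: 5 prop-2-en-1-yl 2-[(1-hydroxy-2-methylpropan-2-yl)oxy]propanoate
Conditions: 3 (4 equiv), BF3·OEt2 (5 mol %), CH2Cl2, −20 → 0 °C; Et3N quench
Reagents that add atoms: none
Why: Lewis-acid-catalysed epoxide alcoholysis, in which the activated oxirane opens at its tertiary carbon (Markovnikov, SN1-like) and so joins the secondary hydroxyl of 3 to the quaternary carbon.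

Step 3
Reactants: 5 hydroxy ester
Product: 6 prop-2-en-1-yl 2-[(2-methyl-1-oxopropan-2-yl)oxy]propanoate
Conditions: Dess–Martin periodinane, pyridine, CH2Cl2, 0 °C → rt (5 used at once)
Reagents that add atoms: none
Why: Dess–Martin oxidation of the neopentyl-type primary alcohol to a non-enolisable aldehyde, run immediately so that 5 cannot lactonise.

Step 4
Reactants: 6 aldehyde ester; 7 methyl 2-[bis(2,2,2-trifluoroethoxy)phosphoryl]acetate
Product: 9 prop-2-en-1-yl 2,6,6-trimethyl-3-oxo-3,6-dihydro-2H-pyran-2-carboxylate (racemic), via (Z)-enoate 8 (not isolated)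
Conditions: 7, KN(SiMe3)2 (1.05 equiv), 18-crown-6, THF, −78 °C; then KN(SiMe3)2 (1.3 equiv), −78 → −40 °C; AcOH quench at −40 °C
Reagents that add atoms: none
Why: Stage one is a Still–Gennari Horner–Wadsworth–Emmons olefination in which the phosphonoacetate carbanion adds to the non-enolisable aldehyde and fast collapse of the electron-poor oxaphosphetane gives the (Z)-enoate 8; stage two is a Dieckmann condensation in which the potassium enolate of the lactate ester, the only carbon acid present, attacks the cis-disposed methyl ester and expels methoxide. The closest known reaction types are the Z-selective olefination of α-alkoxy aldehydes and the Dieckmann closure of diester ethers to 3-oxopyran-2-carboxylates. The six-membered ring closes in the 6-exo-trig mode (enolate carbon C2 onto the ester carbonyl that becomes C3), which is possible only because the new C4=C5 bond is Z. The new fully substituted C2 is formed as a racemate on purpose, since it carries the allyl ester that is expelled in step 5, where the configuration is set. The step needs Z-selectivity (bis(trifluoroethyl) phosphonate with a crown-separated potassium ion), acylation faster than a [2,3]-Wittig shift of the α-alkoxy enolate (six-membered acylation path at low temperature) and no retro-Claisen opening of the non-enolisable β-keto ester (cold acetic acid quench).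

Step 5
Reactants: 9 allyl β-keto ester
Product: 10 (2S)-2,6,6-trimethyl-2-(prop-2-en-1-yl)-2H-pyran-3(6H)-one
Conditions: Pd2(dba)3 (2.5 mol %), (S)-t-BuPHOX (6.25 mol %), THF, 25 °C
Reagents that add atoms: none
Why: Tsuji–Trost decarboxylative asymmetric allylic alkylation, in which zerovalent palladium ionises the allyl ester, loss of CO2 gives a planar palladium 2H-pyran-3-olate (racemic C2 erased) and the PHOX-bound allyl group is delivered to one enolate face to set (S)-C2; C2 is the only nucleophilic carbon because C6 is quaternary and C4=C5 is cross-conjugated.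

Step 6
Reactants: 11 4-methoxy-3-methylphenol
Product: 12 (4-methoxy-3-methylphenoxy)tri(propan-2-yl)silane
Conditions: i-Pr3SiCl, imidazole, DMF, rt
Reagents that add atoms: chlorotri(propan-2-yl)silane, CC(C)[Si](Cl)(C(C)C)C(C)C
Why: Standard silylation of the phenol; the bulky silyl ether is a poor ortho-director and should survive the later base, acid and oxidant.

Step 7
Reactants: 12 aryl silyl ether
Product: 14 ArCH2OH, {2-methoxy-3-methyl-5-[tri(propan-2-yl)silyloxy]phenyl}methanol, via aryllithium 13 (not isolated)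
Conditions: n-BuLi, TMEDA, Et2O, 0 °C → rt; then (CH2O)n, 0 °C → rt; H2O
Reagents that add atoms: paraformaldehyde (source of formaldehyde), C=O
Why: Directed ortho-metalation, in which the methoxy group directs lithiation to its only free ortho position (C5 of the phenol numbering), and the aryllithium is hydroxymethylated.

Step 8
Reactants: 14 benzylic alcohol
Product: 15 ArCH2Br, [3-(bromomethyl)-4-methoxy-5-methylphenoxy]tri(propan-2-yl)silane
Conditions: CBr4, PPh3, CH2Cl2, 0 °C
Reagents that add atoms: tetrabromomethane, BrC(Br)(Br)Br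
Why: Appel bromination of a primary benzylic alcohol under neutral conditions.

Step 9
Reactants: 16 but-3-yn-1-ol; 15 benzylic bromide
Product: 18 (3E)-5-Ar-3-methylpent-3-en-1-ol, via alkenylalane 17 (not isolated)
Conditions: AlMe3 (3 equiv), Cp2ZrCl2 (25 mol %), CH2Cl2, 0 °C → rt; then 15, Pd(PPh3)4 (5 mol %), THF, rt; aq. potassium sodium tartrate
Reagents that add atoms: trimethylaluminium, C[Al](C)C
Why: Negishi zirconium-catalysed carboalumination adds methyl and aluminium syn across the alkyne (methyl to the internal carbon), and palladium-catalysed alkenyl–benzyl cross-coupling with retention gives the E trisubstituted alkene.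

Step 10
Reactants: 18 homoallylic alcohol
Product: 19 (3E)-5-Ar-3-methylpent-3-enal
Conditions: Dess–Martin periodinane, pyridine, CH2Cl2, 0 °C; used crude
Reagents that add atoms: none
Why: Buffered Dess–Martin oxidation should give the β,γ-unsaturated aldehyde without moving the alkene into conjugation.

Step 11
Reactants: 19 aldehyde
Product: 21 triethyl{[(6E)-8-Ar-6-methyloct-6-en-2-yn-4-yl]oxy}silane (racemic at C4), via magnesium alkoxide 20 (not isolated)
Conditions: CH3C≡CMgBr (1.3 equiv), THF, −78 °C; then Et3SiCl, imidazole, 0 °C → rt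
Reagents that add atoms: prop-1-yn-1-ylmagnesium bromide, CC#C[Mg]Br; chlorotriethylsilane, CC[Si](Cl)(CC)CC
Why: 1,2-addition of a weakly basic alkynyl Grignard reagent to the aldehyde and silylation of the alkoxide in the same flask; the carbinol configuration is irrelevant because it is oxidised in step 15.

Step 12
Reactants: 21 silyl-protected propargylic alcohol
Product: 23 triethyl{[(2E,6E)-8-Ar-2-iodo-6-methylocta-2,6-dien-4-yl]oxy}silane, via alkenylzirconocene 22 (not isolated)
Conditions: Cp2Zr(H)Cl (2.2 equiv), THF, rt → 45 °C; then I2, 0 °C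
Reagents that add atoms: iodine, II
Why: syn-Hydrozirconation of the internal alkyne, with zirconium settling on the less hindered methyl-bearing carbon after equilibration, and iodinolysis with retention give the vinyl iodide with iodine trans to the carbinol carbon.

Step 13
Reactants: 10 allyl pyranone; 23 vinyl iodide
Product: 25 (2S)-2-[(4E,8E)-10-Ar-4,8-dimethyl-6-(triethylsilyloxy)deca-4,8-dien-1-yl]-2,6,6-trimethyl-2H-pyran-3(6H)-one (both C6 epimers of the side chain), via alkylborane 24 (not isolated)
Conditions: 9-BBN (1.2 equiv), THF, 0 °C → rt; then 23, PdCl2(dppf) (5 mol %), AsPh3 (10 mol %), K3PO4 (3 M aq.), DMF, rt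
Reagents that add atoms: none
Why: anti-Markovnikov hydroboration of the terminal alkene, expected to be faster than reduction of the hindered ring ketone, followed by B-alkyl Suzuki–Miyaura coupling at zerovalent palladium with retention of the vinyl iodide geometry.

Step 14
Reactants: 25 triethylsilyl ether
Product: 26 (2S)-2-[(4E,8E)-10-Ar-6-hydroxy-4,8-dimethyldeca-4,8-dien-1-yl]-2,6,6-trimethyl-2H-pyran-3(6H)-one
Conditions: PPTS (10 mol %), MeOH/CH2Cl2, 0 °C → rt
Reagents that add atoms: none
Why: Mild acid methanolysis removes the secondary triethylsilyl ether, while the aryl tri(propan-2-yl)silyl ether should be stable to acid.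

Step 15
Reactants: 26 allylic alcohol
Product: 27 (2S)-2-[(4E,8E)-10-Ar-4,8-dimethyl-6-oxodeca-4,8-dien-1-yl]-2,6,6-trimethyl-2H-pyran-3(6H)-one
Conditions: Dess–Martin periodinane, pyridine, CH2Cl2, 0 °C
Reagents that add atoms: none
Why: Buffered Dess–Martin oxidation forms the chain ketone late and under near-neutral conditions, so the β,γ-alkene should not migrate into conjugation.

Step 16
Reactants: 27 silyl-protected target
Product: 28 (2S)-2-[(4E,8E)-10-(5-hydroxy-2-methoxy-3-methylphenyl)-4,8-dimethyl-6-oxodeca-4,8-dien-1-yl]-2,6,6-trimethyl-2H-pyran-3(6H)-one (target)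
Conditions: Bu4NF, AcOH (1:1), THF, 0 °C
Reagents that add atoms: none
Why: Fluoride cleavage of the aryl silyl ether, buffered with acetic acid so that neither the skipped dienone nor the pyranone meets free base.

**Compound list**

1 | lactic acid (racemic) | CC(O)C(=O)O | starting material
2 | prop-2-en-1-ol | C=CCO | starting material
3 | prop-2-en-1-yl 2-hydroxypropanoate | C=CCOC(=O)C(C)O | intermediate
4 | 2,2-dimethyloxirane | CC1(C)CO1 | starting material
5 | prop-2-en-1-yl 2-[(1-hydroxy-2-methylpropan-2-yl)oxy]propanoate | C=CCOC(=O)C(C)OC(C)(C)CO | intermediate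
6 | prop-2-en-1-yl 2-[(2-methyl-1-oxopropan-2-yl)oxy]propanoate | C=CCOC(=O)C(C)OC(C)(C)C=O | intermediate
7 | methyl 2-[bis(2,2,2-trifluoroethoxy)phosphoryl]acetate | COC(=O)CP(=O)(OCC(F)(F)F)OCC(F)(F)F | starting material
8 | methyl (2Z)-4-methyl-4-{[1-oxo-1-(prop-2-en-1-yloxy)propan-2-yl]oxy}pent-2-enoate | C=CCOC(=O)C(C)OC(C)(C)/C=C\C(=O)OC | intermediate
9 | prop-2-en-1-yl 2,6,6-trimethyl-3-oxo-3,6-dihydro-2H-pyran-2-carboxylate (racemic) | C=CCOC(=O)C1(C)OC(C)(C)C=CC1=O | intermediate
10 | (2S)-2,6,6-trimethyl-2-(prop-2-en-1-yl)-2H-pyran-3(6H)-one | C=CC[C@]1(C)OC(C)(C)C=CC1=O | intermediate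
11 | 4-methoxy-3-methylphenol | COc1ccc(O)cc1C | starting material
12 | (4-methoxy-3-methylphenoxy)tri(propan-2-yl)silane | COc1ccc(O[Si](C(C)C)(C(C)C)C(C)C)cc1C | intermediate
13 | {2-methoxy-3-methyl-5-[tri(propan-2-yl)silyloxy]phenyl}lithium | [Li]c1cc(O[Si](C(C)C)(C(C)C)C(C)C)cc(C)c1OC | intermediate
14 | {2-methoxy-3-methyl-5-[tri(propan-2-yl)silyloxy]phenyl}methanol | COc1c(C)cc(O[Si](C(C)C)(C(C)C)C(C)C)cc1CO | intermediate
15 | [3-(bromomethyl)-4-methoxy-5-methylphenoxy]tri(propan-2-yl)silane | COc1c(C)cc(O[Si](C(C)C)(C(C)C)C(C)C)cc1CBr | intermediate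
16 | but-3-yn-1-ol | C#CCCO | starting material
17 | (E)-alkenyldimethylalane of 16, as its O-dimethylaluminium alkoxide | C[Al](C)/C=C(\C)CCO[Al](C)C | intermediate
18 | (3E)-5-Ar-3-methylpent-3-en-1-ol | COc1c(C)cc(O[Si](C(C)C)(C(C)C)C(C)C)cc1C/C=C(\C)CCO | intermediate
19 | (3E)-5-Ar-3-methylpent-3-enal | COc1c(C)cc(O[Si](C(C)C)(C(C)C)C(C)C)cc1C/C=C(\C)CC=O | intermediate
20 | bromomagnesium (6E)-8-Ar-6-methyloct-6-en-2-yn-4-olate | COc1c(C)cc(O[Si](C(C)C)(C(C)C)C(C)C)cc1C/C=C(\C)CC(O[Mg]Br)C#CC | intermediate
21 | triethyl{[(6E)-8-Ar-6-methyloct-6-en-2-yn-4-yl]oxy}silane | COc1c(C)cc(O[Si](C(C)C)(C(C)C)C(C)C)cc1C/C=C(\C)CC(O[Si](CC)(CC)CC)C#CC | intermediate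
22 | (2E,6E)-alkenyl(chlorido)zirconocene from 21, zirconium on C2 | COc1c(C)cc(O[Si](C(C)C)(C(C)C)C(C)C)cc1C/C=C(\C)CC(O[Si](CC)(CC)CC)/C=C(\C)[Zr](Cl)(C1C=CC=C1)C1C=CC=C1 | intermediate
23 | triethyl{[(2E,6E)-8-Ar-2-iodo-6-methylocta-2,6-dien-4-yl]oxy}silane | COc1c(C)cc(O[Si](C(C)C)(C(C)C)C(C)C)cc1C/C=C(\C)CC(O[Si](CC)(CC)CC)/C=C(\C)I | intermediate
24 | (2S)-2-[3-(9-borabicyclo[3.3.1]nonan-9-yl)propyl]-2,6,6-trimethyl-2H-pyran-3(6H)-one | B1(CCC[C@]3(C)OC(C)(C)C=CC3=O)C2CCCC1CCC2 | intermediate
25 | (2S)-2-[(4E,8E)-10-Ar-4,8-dimethyl-6-(triethylsilyloxy)deca-4,8-dien-1-yl]-2,6,6-trimethyl-2H-pyran-3(6H)-one | COc1c(C)cc(O[Si](C(C)C)(C(C)C)C(C)C)cc1C/C=C(\C)CC(O[Si](CC)(CC)CC)/C=C(\C)CCC[C@]1(C)OC(C)(C)C=CC1=O | intermediate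
26 | (2S)-2-[(4E,8E)-10-Ar-6-hydroxy-4,8-dimethyldeca-4,8-dien-1-yl]-2,6,6-trimethyl-2H-pyran-3(6H)-one | COc1c(C)cc(O[Si](C(C)C)(C(C)C)C(C)C)cc1C/C=C(\C)CC(O)/C=C(\C)CCC[C@]1(C)OC(C)(C)C=CC1=O | intermediate
27 | (2S)-2-[(4E,8E)-10-Ar-4,8-dimethyl-6-oxodeca-4,8-dien-1-yl]-2,6,6-trimethyl-2H-pyran-3(6H)-one | COc1c(C)cc(O[Si](C(C)C)(C(C)C)C(C)C)cc1C/C=C(\C)CC(=O)/C=C(\C)CCC[C@]1(C)OC(C)(C)C=CC1=O | intermediate
28 | (2S)-2-[(4E,8E)-10-(5-hydroxy-2-methoxy-3-methylphenyl)-4,8-dimethyl-6-oxodeca-4,8-dien-1-yl]-2,6,6-trimethyl-2H-pyran-3(6H)-one | COc1c(C)cc(O)cc1C/C=C(\C)CC(=O)/C=C(\C)CCC[C@]1(C)OC(C)(C)C=CC1=O | target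

**Summary**

Total step count: 16. Longest linear sequence: 11 steps (steps 6 to 16); the pyranone branch (steps 1 to 5) joins at step 13.

**Steps most likely to fail**

Step 4. The second stage may stall or reverse: liberated methoxide can reopen the non-enolisable β-keto ester (retro-Claisen), the ester enolate can instead undergo a [2,3]-Wittig shift across its tertiary allylic ether, and any E-enoate cannot cyclise. The fallback sets out from 6 and returns at 9, forming C2–C3 and C4=C5 in separate operations with no allylic ether present at the enolate stage. Compound 6 is treated with HC(OMe)3 and PPTS to give the dimethyl acetal prop-2-en-1-yl 2-[(1,1-dimethoxy-2-methylpropan-2-yl)oxy]propanoate F1. Its lithium enolate (LiN(iPr)2, THF, −78 °C) is C-acetylated with N-methoxy-N-methylacetamide (Claisen-type acylation) to prop-2-en-1-yl 2-[(1,1-dimethoxy-2-methylpropan-2-yl)oxy]-2-methyl-3-oxobutanoate F2. Aqueous TsOH in acetone then releases the keto aldehyde prop-2-en-1-yl 2-methyl-2-[(2-methyl-1-oxopropan-2-yl)oxy]-3-oxobutanoate F3, which on warming with the same acid in toluene under water removal should close by intramolecular aldol condensation to 9.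

Step 5. Facial discrimination at the planar palladium 2H-pyran-3-olate may be poor, because the ring oxygen next to the enolate carbon differs from the carbocyclic models. The fallback sets out from 9 and returns at 10, taking the configuration from a separation instead of from the catalyst. Compound 9 is allylated with the achiral catalyst Pd(PPh3)4 (THF, rt) to racemic 2,6,6-trimethyl-2-(prop-2-en-1-yl)-2H-pyran-3(6H)-one F4. The enantiomers are then separated by preparative chromatography on a chiral stationary phase (amylose tris(3,5-dimethylphenylcarbamate), CO2/propan-2-ol), and the (S)-enantiomer is 10.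

Step 13. 9-BBN may reduce the ring ketone in competition with hydroboration of the allyl group, which consumes the borane and erodes the coupling. The fallback sets out from 10 and returns at 27, masking the ketone at the alcohol oxidation level. Luche reduction of 10 (NaBH4, CeCl3·7H2O, MeOH, −78 °C) gives (2S)-2,6,6-trimethyl-2-(prop-2-en-1-yl)-3,6-dihydro-2H-pyran-3-ol F5 as both C3 epimers. Silylation (Et3SiCl, imidazole) gives its triethylsilyl ether F6. Hydroboration with 9-BBN and Suzuki–Miyaura coupling with 23 under the conditions of step 13 give the bis(triethylsilyl) ether of the coupled diol F7. PPTS in MeOH removes both triethylsilyl groups to give (2S)-2-[(4E,8E)-10-Ar-6-hydroxy-4,8-dimethyldeca-4,8-dien-1-yl]-2,6,6-trimethyl-3,6-dihydro-2H-pyran-3-ol F8. Dess–Martin periodinane (excess, pyridine, CH2Cl2) then oxidises both allylic carbinols to 27.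

**Further compounds**

F1 | step 4 | prop-2-en-1-yl 2-[(1,1-dimethoxy-2-methylpropan-2-yl)oxy]propanoate | C=CCOC(=O)C(C)OC(C)(C)C(OC)OC
F2 | step 4 | prop-2-en-1-yl 2-[(1,1-dimethoxy-2-methylpropan-2-yl)oxy]-2-methyl-3-oxobutanoate | C=CCOC(=O)C(C)(OC(C)(C)C(OC)OC)C(C)=O
F3 | step 4 | prop-2-en-1-yl 2-methyl-2-[(2-methyl-1-oxopropan-2-yl)oxy]-3-oxobutanoate | C=CCOC(=O)C(C)(OC(C)(C)C=O)C(C)=O
F4 | step 5 | racemic 2,6,6-trimethyl-2-(prop-2-en-1-yl)-2H-pyran-3(6H)-one | C=CCC1(C)OC(C)(C)C=CC1=O
F5 | step 13 | (2S)-2,6,6-trimethyl-2-(prop-2-en-1-yl)-3,6-dihydro-2H-pyran-3-ol (both C3 epimers) | C=CC[C@]1(C)OC(C)(C)C=CC1O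
F6 | step 13 | triethyl{[(2S)-2,6,6-trimethyl-2-(prop-2-en-1-yl)-3,6-dihydro-2H-pyran-3-yl]oxy}silane | C=CC[C@]1(C)OC(C)(C)C=CC1O[Si](CC)(CC)CC
F7 | step 13 | bis(triethylsilyl) ether of (2S)-2-[(4E,8E)-10-Ar-6-hydroxy-4,8-dimethyldeca-4,8-dien-1-yl]-2,6,6-trimethyl-3,6-dihydro-2H-pyran-3-ol | COc1c(C)cc(O[Si](C(C)C)(C(C)C)C(C)C)cc1C/C=C(\C)CC(O[Si](CC)(CC)CC)/C=C(\C)CCC[C@]1(C)OC(C)(C)C=CC1O[Si](CC)(CC)CC
F8 | step 13 | (2S)-2-[(4E,8E)-10-Ar-6-hydroxy-4,8-dimethyldeca-4,8-dien-1-yl]-2,6,6-trimethyl-3,6-dihydro-2H-pyran-3-ol | COc1c(C)cc(O[Si](C(C)C)(C(C)C)C(C)C)cc1C/C=C(\C)CC(O)/C=C(\C)CCC[C@]1(C)OC(C)(C)C=CC1O
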